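**Retrosynthetic overview**
1. The last ring (C7–O–C9') closes by SN2 attack of the stereodefined C7 carbinol on a primary C9' mesylate, with retention at C7. Global desilylation follows.
2. The first tetrahydrofuran ring (C7'–O–C9) closes by ionising the benzylic C7' carbinol of a triol. The aryl group settles trans to both ring neighbours.
3. The key C7'–C8' bond comes from an intermolecular aldol between the lithium enolate of a (4R)-4-substituted γ-butyrolactone and the dihydrobenzofuran-5-carbaldehyde. This sets C8'.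
4. The lactone comes from an Evans syn aldol (C7–C8 bond) of an N-pent-4-enoyl oxazolidinone with silylated syringaldehyde, then auxiliary reduction and alkene cleavage.
5. The cis-dihydrobenzofuran comes from a dirhodium-catalysed 1,5 C–H insertion of an aryldiazoacetate made from 4-bromoguaiacol and vanillin. Ring order: dihydrobenzofuran, temporary lactone, tetrahydrofuran ring A, tetrahydrofuran ring B.

**Assumption:** the SMILES is read literally. It encodes a 2,3-cis (2S,3S) dihydrobenzofuran and a bis-exo (7S,8R,7'S,8'R) furofuran.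

**Numbering and abbreviations:** C7–C9 is the syringyl half and C7'–C9' is the benzofuran half. TIPS = triisopropylsilyl, TES = triethylsilyl, TBDPS = tert-butyldiphenylsilyl. ArS = 3,5-dimethoxy-4-(TIPSO)phenyl. ArB = (2S,3S)-3-(TBDPSO-methyl)-7-methoxy-2-[3-methoxy-4-(TIPSO)phenyl]-2,3-dihydrobenzofuran-5-yl.

Step 1
Reactants: 1 vanillin
Product: 2 3-methoxy-4-(triisopropylsilyloxy)benzaldehyde
Conditions: TIPSCl, imidazole, DMF, rt
Reagents that add atoms: chlorotriisopropylsilane, CC(C)[Si](Cl)(C(C)C)C(C)C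
Why: Phenol silylation gives a base-, hydride- and organolithium-stable aryl TIPS ether that fluoride removes at the end.

Step 2
Reactants: 2 3-methoxy-4-(triisopropylsilyloxy)benzaldehyde
Product: 3 [3-methoxy-4-(triisopropylsilyloxy)phenyl]methanol
Conditions: NaBH4, MeOH, 0 °C
Reagents that add atoms: none
Why: Borohydride reduction of an aromatic aldehyde is clean and leaves the aryl silyl ether untouched.

Step 3
Reactants: 4 4-bromo-2-methoxyphenol; 5 allyl bromide
Product: 6 1-(allyloxy)-4-bromo-2-methoxybenzene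
Conditions: K2CO3, acetone, reflux
Reagents that add atoms: none
Why: Williamson O-allylation of a phenoxide with a reactive allylic halide is essentially quantitative.

Step 4
Reactants: 6 1-(allyloxy)-4-bromo-2-methoxybenzene
Product: 7 2-allyl-4-bromo-6-methoxyphenol
Conditions: N,N-diethylaniline, 200 °C
Reagents that add atoms: none
Why: In this aromatic Claisen rearrangement only one ortho position is free, so the allyl group lands regiospecifically next to the phenol.

Step 5
Reactants: 7 2-allyl-4-bromo-6-methoxyphenol; 3 [3-methoxy-4-(triisopropylsilyloxy)phenyl]methanol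
Product: 8 1-allyl-5-bromo-3-methoxy-2-[3-methoxy-4-(triisopropylsilyloxy)benzyloxy]benzene
Conditions: PPh3, DIAD, THF, 0 °C → rt
Reagents that add atoms: none
Why: Mitsunobu etherification joins the acidic phenol to the primary benzylic alcohol under neutral conditions, avoiding an unstable 4-silyloxybenzyl halide and base that would strip the aryl TIPS ether.

Step 6
Reactants: 8 1-allyl-5-bromo-3-methoxy-2-[3-methoxy-4-(triisopropylsilyloxy)benzyloxy]benzene
Product: 10 2-{5-bromo-3-methoxy-2-[3-methoxy-4-(triisopropylsilyloxy)benzyloxy]phenyl}acetaldehyde, via vicinal diol 9 (not isolated)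
Conditions: OsO4 (2 mol %), NaIO4, 2,6-lutidine, dioxane/H2O, rt
Reagents that add atoms: NaIO4, [Na+].[O-]I(=O)(=O)=O (oxygen handed on by catalytic OsO4, O=[Os](=O)(=O)=O)
Why: Lemieux–Johnson cleavage attacks only the terminal alkene and, unlike ozone, spares the electron-rich arenes, while lutidine buffers the medium.

Step 7
Reactants: 10 2-{5-bromo-3-methoxy-2-[3-methoxy-4-(triisopropylsilyloxy)benzyloxy]phenyl}acetaldehyde
Product: 11 2-{5-bromo-3-methoxy-2-[3-methoxy-4-(triisopropylsilyloxy)benzyloxy]phenyl}acetic acid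
Conditions: NaClO2, NaH2PO4, 2-methylbut-2-ene, t-BuOH/H2O, 0 °C → rt
Reagents that add atoms: NaClO2, [Na+].[O-]Cl=O
Why: Pinnick oxidation converts the sensitive arylacetaldehyde to the acid at pH 4–5, and the alkene scavenger prevents ring chlorination.

Step 8
Reactants: 11 2-{5-bromo-3-methoxy-2-[3-methoxy-4-(triisopropylsilyloxy)benzyloxy]phenyl}acetic acid
Product: 12 methyl 2-{5-bromo-3-methoxy-2-[3-methoxy-4-(triisopropylsilyloxy)benzyloxy]phenyl}acetate
Conditions: Me3SiCHN2, toluene/MeOH 4:1, 0 °C → rt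
Reagents that add atoms: trimethylsilyldiazomethane, C[Si](C)(C)C=[N+]=[N-]
Why: Diazoalkane esterification is neutral and fast, so neither the benzyl aryl ether nor the silyl ether is at risk.

Step 9
Reactants: 12 methyl 2-{5-bromo-3-methoxy-2-[3-methoxy-4-(triisopropylsilyloxy)benzyloxy]phenyl}acetate
Product: 13 methyl 2-diazo-2-{5-bromo-3-methoxy-2-[3-methoxy-4-(triisopropylsilyloxy)benzyloxy]phenyl}acetate
Conditions: 4-acetamidobenzenesulfonyl azide, DBU, MeCN, 0 °C → rt
Reagents that add atoms: 4-acetamidobenzenesulfonyl azide, CC(=O)Nc1ccc(cc1)S(=O)(=O)N=[N+]=[N-]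
Why: Regitz diazo transfer onto an arylacetate with DBU is the standard, dependable entry to donor/acceptor diazo esters.

Step 10
Reactants: 13 methyl 2-diazo-2-{5-bromo-3-methoxy-2-[3-methoxy-4-(triisopropylsilyloxy)benzyloxy]phenyl}acetate
Product: 14 methyl (2S,3R)-5-bromo-7-methoxy-2-[3-methoxy-4-(triisopropylsilyloxy)phenyl]-2,3-dihydrobenzofuran-3-carboxylate (2,3-cis)
Conditions: dirhodium tetrakis[N-phthaloyl-(R)-tert-leucinate], Rh2(R-PTTL)4 (1 mol %), toluene, −60 °C
Reagents that add atoms: none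
Why: In this intramolecular carbenoid 1,5 C–H insertion into the activated benzylic ether C–H, the phthalimide-walled catalyst closes the ring cis, and since S ligands give 2R,3S esters in this substrate class the R ligands set C2 (S) and C3 together.

Step 11
Reactants: 14 methyl (2S,3R)-cis-dihydrobenzofuran-3-carboxylate
Product: 15 {(2S,3S)-5-bromo-7-methoxy-2-[3-methoxy-4-(triisopropylsilyloxy)phenyl]-2,3-dihydrobenzofuran-3-yl}methanol (cis)
Conditions: i-Bu2AlH (3 equiv), CH2Cl2, −78 → −40 °C; aq potassium sodium tartrate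
Reagents that add atoms: none
Why: The non-basic, Lewis-acidic hydride reduces the ester through to the alcohol at low temperature without enolising C3, so the cis relationship survives and only the C3 descriptor changes, by priority.

Step 12
Reactants: 15 cis-(2S,3S) bromo alcohol
Product: 16 tert-butyldiphenylsilyl ether of 15
Conditions: TBDPSCl, imidazole, DMF, rt
Reagents that add atoms: tert-butylchlorodiphenylsilane, CC(C)(C)[Si](Cl)(c1ccccc1)c1ccccc1
Why: Primary alcohol silylation installs a group that outlasts the later acidic and HF·pyridine steps yet falls to fluoride ion at the end.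

Step 13
Reactants: 16 tert-butyldiphenylsilyl ether of 15
Product: 18 (2S,3S)-3-[(tert-butyldiphenylsilyloxy)methyl]-7-methoxy-2-[3-methoxy-4-(triisopropylsilyloxy)phenyl]-2,3-dihydrobenzofuran-5-carbaldehyde (ArB–CHO), via aryllithium 17 (not isolated)
Conditions: n-BuLi (1.05 equiv), THF, −78 °C; DMF, −78 → 0 °C; H2O
Reagents that add atoms: N,N-dimethylformamide, CN(C)C=O
Why: Bromine–lithium exchange is faster than any deprotonation at −78 °C, and DMF formylation (Bouveault type) delivers the aldehyde without touching C2 or C3.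

Step 14
Reactants: 19 syringaldehyde
Product: 20 3,5-dimethoxy-4-(triisopropylsilyloxy)benzaldehyde (ArS–CHO)
Conditions: TIPSOTf, 2,6-lutidine, CH2Cl2, 0 °C → rt
Reagents that add atoms: triisopropylsilyl triflate, CC(C)[Si](OS(=O)(=O)C(F)(F)F)(C(C)C)C(C)C
Why: The silyl triflate overcomes the hindrance of the doubly flanked phenol, and the aldehyde cannot enolise.

Step 15
Reactants: 21 (S)-4-benzyloxazolidin-2-one; 22 pent-4-enoyl chloride
Product: 24 (S)-4-benzyl-3-(pent-4-enoyl)oxazolidin-2-one, via N-lithio oxazolidinone 23 (not isolated)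
Conditions: n-BuLi, THF, −78 °C; 22, −78 → 0 °C
Reagents that add atoms: none
Why: N-acylation of the lithiated Evans auxiliary with an acid chloride is routine and high yielding.

Step 16
Reactants: 24 (S)-4-benzyl-3-(pent-4-enoyl)oxazolidin-2-one; 20 3,5-dimethoxy-4-(triisopropylsilyloxy)benzaldehyde
Product: 26 (S)-4-benzyl-3-{(2S)-2-[(S)-hydroxy(ArS)methyl]pent-4-enoyl}oxazolidin-2-one, via Z-boron enolate 25 (not isolated)
Conditions: n-Bu2BOTf, Et3N, CH2Cl2, 0 °C; 20, −78 → 0 °C; pH 7 buffer, MeOH, 30% H2O2, 0 °C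
Reagents that add atoms: none
Why: In the Evans syn aldol the Z-boron enolate reacts through a Zimmerman–Traxler chair on the face away from the benzyl group, giving the 2S,3S adduct (>95:5), which is C7 (S) and C8 of the target (C8 is labelled R once C9 is reduced).

Step 17
Reactants: 26 Evans syn aldol adduct
Product: 27 triethylsilyl ether of 26
Conditions: Et3SiOTf, 2,6-lutidine, CH2Cl2, −78 → 0 °C
Reagents that add atoms: triethylsilyl triflate, CC[Si](CC)(CC)OS(=O)(=O)C(F)(F)F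
Why: Silylation with triflate and lutidine avoids retro-aldol, and TES is the one silyl group that can later be removed selectively.

Step 18
Reactants: 27 triethylsilyl ether of 26
Product: 28 (2R)-2-[(S)-ArS(triethylsilyloxy)methyl]pent-4-en-1-ol
Conditions: LiBH4, MeOH (1 equiv), THF, 0 °C
Reagents that add atoms: none
Why: Reductive removal of the auxiliary turns the imide carbonyl into C9H2OH without epimerising C8 and returns the oxazolidinone.

Step 19
Reactants: 28 (2R)-2-[(S)-ArS(triethylsilyloxy)methyl]pent-4-en-1-ol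
Product: 31 (4R)-4-[(S)-ArS(triethylsilyloxy)methyl]tetrahydrofuran-2-ol (anomer mixture), via triol 29 (not isolated), via hydroxy aldehyde 30 (not isolated)
Conditions: OsO4 (2 mol %), NaIO4, 2,6-lutidine, dioxane/H2O, rt
Reagents that add atoms: NaIO4, [Na+].[O-]I(=O)(=O)=O (oxygen handed on by catalytic OsO4, O=[Os](=O)(=O)=O)
Why: Lemieux–Johnson cleavage removes the terminal carbon, and the resulting γ-hydroxy aldehyde closes spontaneously to the five-membered lactol.

Step 20
Reactants: 31 lactol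
Product: 32 (4R)-4-[(S)-ArS(triethylsilyloxy)methyl]dihydrofuran-2(3H)-one
Conditions: Pr4N[RuO4] (5 mol %), N-methylmorpholine N-oxide, 4 Å molecular sieves, CH2Cl2, rt
Reagents that add atoms: none
Why: Ley–Griffith oxidation converts lactols to lactones under neutral conditions that the TES and TIPS ethers tolerate.

Step 21
Reactants: 32 (4R)-lactone (1.3 equiv); 18 ArB–CHO
Product: 34 (3S,4R)-3-[hydroxy(ArB)methyl]-4-[(S)-ArS(triethylsilyloxy)methyl]dihydrofuran-2(3H)-one (C7' epimer mixture), via lithium enolate 33 (not isolated)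
Conditions: LiN(SiMe3)2, THF, −78 °C; 18, −78 °C; AcOH quench at −78 °C
Reagents that add atoms: none
Why: In this intermolecular lithium-enolate aldol the aldehyde approaches anti to the bulky C4 substituent, giving the 3,4-trans lactone that fixes C8' (R in the target), while the mixed C7' carbinol is corrected in step 23.

Step 22
Reactants: 34 aldol adduct
Product: 35 (2R,3R)-2-[(S)-ArS(triethylsilyloxy)methyl]-3-[hydroxy(ArB)methyl]butane-1,4-diol
Conditions: LiAlH4, THF, 0 °C; H2O/NaOH work-up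
Reagents that add atoms: none
Why: Hydride reduction of the lactone outruns retro-aldol at 0 °C, touches no stereocentre and leaves all silyl ethers in place.

Step 23
Reactants: 35 triol
Product: 36 {(2S,3R,4R)-2-ArB-4-[(S)-ArS(triethylsilyloxy)methyl]tetrahydrofuran-3-yl}methanol (ring A)
Conditions: (1S)-camphor-10-sulfonic acid (10 mol %), 4 Å molecular sieves, CH2Cl2, −20 → 0 °C
Reagents that add atoms: none
Why: In this acid-catalysed SN1 cyclodehydration only the very electron-rich C7' carbinol ionises and only the C9 hydroxyl can form a five-membered ring (C9'–OH would give an oxetane and C7–O is blocked), so both epimers converge on the 7'S isomer with the aryl trans to both cis-disposed neighbours.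

Step 24
Reactants: 36 TES-protected tetrahydrofuran alcohol
Product: 37 (S)-ArS{(3R,4R,5S)-5-ArB-4-(hydroxymethyl)tetrahydrofuran-3-yl}methanol (C7, C9' diol)
Conditions: HF·pyridine, pyridine, THF, 0 °C
Reagents that add atoms: none
Why: Buffered acidic fluoride cleaves the alkyl TES ether orders of magnitude faster than the TBDPS and aryl TIPS ethers and is too weakly acidic to ionise any benzylic C–O bond.

Step 25
Reactants: 37 C7, C9' diol
Product: 39 tris-silylated furofuran (target carrying two aryl TIPS ethers plus one TBDPS ether), via primary mesylate 38 (not isolated)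
Conditions: MsCl (1.1 equiv), Et3N, CH2Cl2, −20 °C; crude 38, NaH, THF, 0 °C → rt
Reagents that add atoms: none
Why: Selective mesylation of the primary alcohol followed by intramolecular Williamson 5-exo-tet closure breaks no bond at C7, so the Evans-derived 7S centre is retained and the aryl ends exo on the cis-fused bicycle (ring B).

Step 26
Reactants: 39 tris-silylated furofuran
Product: 40 target CNP0126146.1
Conditions: Bu4NF/AcOH 1:1 (6 equiv), THF, 0 °C → rt
Reagents that add atoms: none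
Why: Acetic-acid-buffered fluoride desilylation frees both phenols and the primary alcohol without building up phenoxide, which could open the cis-dihydrobenzofuran or the syringyl benzylic ether through a quinone methide.

**Compound list**
1 | vanillin | COc1cc(C=O)ccc1O | starting material
2 | 3-methoxy-4-(triisopropylsilyloxy)benzaldehyde | COc1cc(C=O)ccc1O[Si](C(C)C)(C(C)C)C(C)C | intermediate
3 | [3-methoxy-4-(triisopropylsilyloxy)phenyl]methanol | COc1cc(CO)ccc1O[Si](C(C)C)(C(C)C)C(C)C | intermediate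
4 | 4-bromo-2-methoxyphenol | COc1cc(Br)ccc1O | starting material
5 | allyl bromide | C=CCBr | starting material
6 | 1-(allyloxy)-4-bromo-2-methoxybenzene | C=CCOc1ccc(Br)cc1OC | intermediate
7 | 2-allyl-4-bromo-6-methoxyphenol | C=CCc1cc(Br)cc(OC)c1O | intermediate
8 | 1-allyl-5-bromo-3-methoxy-2-[3-methoxy-4-(triisopropylsilyloxy)benzyloxy]benzene | C=CCc1cc(Br)cc(OC)c1OCc1ccc(O[Si](C(C)C)(C(C)C)C(C)C)c(OC)c1 | intermediate
9 | 3-aryl-propane-1,2-diol from 8 (not isolated, racemic carbinol) | OCC(O)Cc1cc(Br)cc(OC)c1OCc1ccc(O[Si](C(C)C)(C(C)C)C(C)C)c(OC)c1 | intermediate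
10 | arylacetaldehyde | O=CCc1cc(Br)cc(OC)c1OCc1ccc(O[Si](C(C)C)(C(C)C)C(C)C)c(OC)c1 | intermediate
11 | arylacetic acid | OC(=O)Cc1cc(Br)cc(OC)c1OCc1ccc(O[Si](C(C)C)(C(C)C)C(C)C)c(OC)c1 | intermediate
12 | methyl arylacetate | COC(=O)Cc1cc(Br)cc(OC)c1OCc1ccc(O[Si](C(C)C)(C(C)C)C(C)C)c(OC)c1 | intermediate
13 | methyl aryldiazoacetate | COC(=O)C(=[N+]=[N-])c1cc(Br)cc(OC)c1OCc1ccc(O[Si](C(C)C)(C(C)C)C(C)C)c(OC)c1 | intermediate
14 | methyl (2S,3R)-cis-5-bromo-7-methoxy-2-[3-methoxy-4-(TIPSO)phenyl]-2,3-dihydrobenzofuran-3-carboxylate | COc1cc([C@H]2Oc3c(OC)cc(Br)cc3[C@H]2C(=O)OC)ccc1O[Si](C(C)C)(C(C)C)C(C)C | intermediate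
15 | (2S,3S)-cis bromo alcohol | COc1cc([C@H]2Oc3c(OC)cc(Br)cc3[C@H]2CO)ccc1O[Si](C(C)C)(C(C)C)C(C)C | intermediate
16 | TBDPS ether of 15 | COc1cc([C@H]2Oc3c(OC)cc(Br)cc3[C@H]2CO[Si](c4ccccc4)(c4ccccc4)C(C)(C)C)ccc1O[Si](C(C)C)(C(C)C)C(C)C | intermediate
17 | 5-lithio derivative of 16 (not isolated) | COc1cc([C@H]2Oc3c(OC)cc([Li])cc3[C@H]2CO[Si](c4ccccc4)(c4ccccc4)C(C)(C)C)ccc1O[Si](C(C)C)(C(C)C)C(C)C | intermediate
18 | ArB–CHO, (2S,3S)-cis-dihydrobenzofuran-5-carbaldehyde | COc1cc([C@H]2Oc3c(OC)cc(C=O)cc3[C@H]2CO[Si](c4ccccc4)(c4ccccc4)C(C)(C)C)ccc1O[Si](C(C)C)(C(C)C)C(C)C | intermediate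
19 | syringaldehyde | COc1cc(C=O)cc(OC)c1O | starting material
20 | 3,5-dimethoxy-4-(triisopropylsilyloxy)benzaldehyde | COc1cc(C=O)cc(OC)c1O[Si](C(C)C)(C(C)C)C(C)C | intermediate
21 | (S)-4-benzyloxazolidin-2-one | O=C1N[C@@H](Cc2ccccc2)CO1 | starting material
22 | pent-4-enoyl chloride | C=CCCC(=O)Cl | starting material
23 | N-lithio-(S)-4-benzyloxazolidin-2-one (not isolated) | [Li]N1C(=O)OC[C@@H]1Cc1ccccc1 | intermediate
24 | (S)-4-benzyl-3-(pent-4-enoyl)oxazolidin-2-one | C=CCCC(=O)N1C(=O)OC[C@@H]1Cc1ccccc1 | intermediate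
25 | Z-dibutylboron enolate of 24 (not isolated) | C=CC/C=C(\OB(CCCC)CCCC)N1C(=O)OC[C@@H]1Cc1ccccc1 | intermediate
26 | Evans syn aldol adduct (2S, carbinol S, auxiliary S) | C=CC[C@@H]([C@H](O)c1cc(OC)c(O[Si](C(C)C)(C(C)C)C(C)C)c(OC)c1)C(=O)N1C(=O)OC[C@@H]1Cc1ccccc1 | intermediate
27 | TES ether of 26 | C=CC[C@@H]([C@H](O[Si](CC)(CC)CC)c1cc(OC)c(O[Si](C(C)C)(C(C)C)C(C)C)c(OC)c1)C(=O)N1C(=O)OC[C@@H]1Cc1ccccc1 | intermediate
28 | (2R)-2-[(S)-ArS(TESO)methyl]pent-4-en-1-ol | C=CC[C@@H]([C@H](O[Si](CC)(CC)CC)c1cc(OC)c(O[Si](C(C)C)(C(C)C)C(C)C)c(OC)c1)CO | intermediate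
29 | pentane-1,2,5-triol from 28 (not isolated, mixed at the new carbinol) | OCC(O)C[C@@H]([C@H](O[Si](CC)(CC)CC)c1cc(OC)c(O[Si](C(C)C)(C(C)C)C(C)C)c(OC)c1)CO | intermediate
30 | γ-hydroxy aldehyde (not isolated) | O=CC[C@@H]([C@H](O[Si](CC)(CC)CC)c1cc(OC)c(O[Si](C(C)C)(C(C)C)C(C)C)c(OC)c1)CO | intermediate
31 | lactol (anomer mixture) | OC1C[C@@H]([C@H](O[Si](CC)(CC)CC)c2cc(OC)c(O[Si](C(C)C)(C(C)C)C(C)C)c(OC)c2)CO1 | intermediate
32 | (4R)-4-[(S)-ArS(TESO)methyl]dihydrofuran-2(3H)-one | O=C1C[C@@H]([C@H](O[Si](CC)(CC)CC)c2cc(OC)c(O[Si](C(C)C)(C(C)C)C(C)C)c(OC)c2)CO1 | intermediate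
33 | lithium enolate of 32 (not isolated) | [Li]OC1=C[C@@H]([C@H](O[Si](CC)(CC)CC)c2cc(OC)c(O[Si](C(C)C)(C(C)C)C(C)C)c(OC)c2)CO1 | intermediate
34 | (3S,4R)-trans aldol lactone, C7' epimer mixture | COc1cc([C@H]2Oc3c(OC)cc(C(O)[C@H]4C(=O)OC[C@@H]4[C@H](O[Si](CC)(CC)CC)c4cc(OC)c(O[Si](C(C)C)(C(C)C)C(C)C)c(OC)c4)cc3[C@H]2CO[Si](c4ccccc4)(c4ccccc4)C(C)(C)C)ccc1O[Si](C(C)C)(C(C)C)C(C)C | intermediate
35 | (8R,8'R)-triol, C7' epimer mixture | COc1cc([C@H]2Oc3c(OC)cc(C(O)[C@@H](CO)[C@H](CO)[C@H](O[Si](CC)(CC)CC)c4cc(OC)c(O[Si](C(C)C)(C(C)C)C(C)C)c(OC)c4)cc3[C@H]2CO[Si](c4ccccc4)(c4ccccc4)C(C)(C)C)ccc1O[Si](C(C)C)(C(C)C)C(C)C | intermediate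
36 | ring A tetrahydrofuran (7'S,8'R,8R,7S), C7–OTES, C9'–OH | COc1cc([C@H]2Oc3c(OC)cc([C@H]4OC[C@H]([C@H](O[Si](CC)(CC)CC)c5cc(OC)c(O[Si](C(C)C)(C(C)C)C(C)C)c(OC)c5)[C@@H]4CO)cc3[C@H]2CO[Si](c4ccccc4)(c4ccccc4)C(C)(C)C)ccc1O[Si](C(C)C)(C(C)C)C(C)C | intermediate
37 | C7, C9' diol | COc1cc([C@H]2Oc3c(OC)cc([C@H]4OC[C@H]([C@H](O)c5cc(OC)c(O[Si](C(C)C)(C(C)C)C(C)C)c(OC)c5)[C@@H]4CO)cc3[C@H]2CO[Si](c4ccccc4)(c4ccccc4)C(C)(C)C)ccc1O[Si](C(C)C)(C(C)C)C(C)C | intermediate
38 | C9' mesylate of 37 (not isolated) | COc1cc([C@H]2Oc3c(OC)cc([C@H]4OC[C@H]([C@H](O)c5cc(OC)c(O[Si](C(C)C)(C(C)C)C(C)C)c(OC)c5)[C@@H]4COS(C)(=O)=O)cc3[C@H]2CO[Si](c4ccccc4)(c4ccccc4)C(C)(C)C)ccc1O[Si](C(C)C)(C(C)C)C(C)C | intermediate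
39 | tris-silylated furofuran | COc1cc([C@H]2Oc3c(OC)cc([C@H]4OC[C@H]5[C@@H]4CO[C@@H]5c4cc(OC)c(O[Si](C(C)C)(C(C)C)C(C)C)c(OC)c4)cc3[C@H]2CO[Si](c4ccccc4)(c4ccccc4)C(C)(C)C)ccc1O[Si](C(C)C)(C(C)C)C(C)C | intermediate
40 | CNP0126146.1 | COc1cc([C@H]2Oc3c(OC)cc([C@H]4OC[C@H]5[C@@H]4CO[C@@H]5c4cc(OC)c(O)c(OC)c4)cc3[C@H]2CO)ccc1O | target

**Total steps:** 26.
**Longest linear sequence:** 17 (steps 3–13, then 21–26).

**Three steps most likely to fail**

**Step 10 (C–H insertion).**
- The substrate is more crowded (methoxy next to the benzyloxy group) and more electron-rich than the usual cases.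
- The cis ratio or ee may therefore fall short, and the sense of induction rests on analogy.
- The fallback sets out from acid 11 and comes back at alcohol 15. It replaces catalyst-only enantiocontrol with a covalent auxiliary, so the two cis products are separable diastereomers.
- Acid 11 is esterified with (−)-menthol (N,N'-dicyclohexylcarbodiimide, DMAP) to the menthyl arylacetate F1.
- Diazo transfer as in step 9 gives the menthyl aryldiazoacetate F2.
- Insertion with the same cis-selective dirhodium tetracarboxylate gives the cis esters. The (2S,3R) menthyl ester F3 is purified by crystallisation or chromatography and its configuration is checked.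
- i-Bu2AlH then gives 15 in diastereomerically derived enantiopurity.

**Step 21 (key aldol).**
- Both partners are bulky and the addition is reversible, so conversion may stall or retro-aldol may occur on work-up.
- The fallback sets out from aldehyde 18 and comes back at 34. It replaces the aldol with an irreversible Claisen-type acylation followed by ketone reduction.
- Aldehyde 18 is oxidised (NaClO2, NaH2PO4, 2-methylbut-2-ene) to the benzofuran-5-carboxylic acid F4.
- 1,1'-Carbonyldiimidazole converts it into the acyl imidazole F5.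
- Enolate 33, made with 2.2 equiv LiN(SiMe3)2, is C-acylated to the trans β-keto lactone F6. Its deprotonation drives the reaction to completion.
- NaBH4/CeCl3 in MeOH at −40 °C reduces the aryl ketone to 34. The C7' ratio does not matter.

**Step 23 (acid ring closure).**
- The acid could epimerise C2 of the cis-dihydrobenzofuran by opening it.
- It could also remove TES early, after which C7–OH would trap the cation as a 2,5-diaryl tetrahydrofuran.
- A third risk is Friedel–Crafts closure onto ArS.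
- The fallback sets out from 34 and comes back at mesylate 38. It avoids any cation by closing ring A through SN2 at a primary carbon.
- The epimers of 34 are separated to give the 7'S aldol lactone F7. The remaining 7'R material is oxidised with Dess–Martin periodinane to F6 and re-reduced into 34.
- LiAlH4 gives the 7'S triol F8.
- MsCl (2.1 equiv) and Et3N at −20 °C give the 9,9'-bis-mesylate F9.
- With NaH, the C7' alkoxide displaces only the C9 mesylate, because five-membered closure beats four-membered closure. Configuration is retained, giving the TES-protected tetrahydrofuran mesylate F10.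
- HF·pyridine/pyridine then gives 38, which is closed as in step 25.

**Further compounds**
F1 | step 10 | (1R,2S,5R)-menthyl 2-{5-bromo-3-methoxy-2-[3-methoxy-4-(triisopropylsilyloxy)benzyloxy]phenyl}acetate | O=C(Cc1cc(Br)cc(OC)c1OCc1ccc(O[Si](C(C)C)(C(C)C)C(C)C)c(OC)c1)O[C@@H]1C[C@H](C)CC[C@H]1C(C)C
F2 | step 10 | (1R,2S,5R)-menthyl 2-diazo-2-arylacetate | O=C(C(=[N+]=[N-])c1cc(Br)cc(OC)c1OCc1ccc(O[Si](C(C)C)(C(C)C)C(C)C)c(OC)c1)O[C@@H]1C[C@H](C)CC[C@H]1C(C)C
F3 | step 10 | (1R,2S,5R)-menthyl (2S,3R)-cis-5-bromo-7-methoxy-2-[3-methoxy-4-(TIPSO)phenyl]-2,3-dihydrobenzofuran-3-carboxylate | COc1cc([C@H]2Oc3c(OC)cc(Br)cc3[C@H]2C(=O)O[C@@H]4C[C@H](C)CC[C@H]4C(C)C)ccc1O[Si](C(C)C)(C(C)C)C(C)C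
F4 | step 21 | ArB–CO2H, (2S,3S)-cis-dihydrobenzofuran-5-carboxylic acid | COc1cc([C@H]2Oc3c(OC)cc(C(=O)O)cc3[C@H]2CO[Si](c4ccccc4)(c4ccccc4)C(C)(C)C)ccc1O[Si](C(C)C)(C(C)C)C(C)C
F5 | step 21 | ArB–C(O)-imidazol-1-yl | COc1cc([C@H]2Oc3c(OC)cc(C(=O)n4ccnc4)cc3[C@H]2CO[Si](c4ccccc4)(c4ccccc4)C(C)(C)C)ccc1O[Si](C(C)C)(C(C)C)C(C)C
F6 | step 21 | (3S,4R)-trans-3-(ArB-carbonyl)-4-[(S)-ArS(TESO)methyl]dihydrofuran-2(3H)-one | COc1cc([C@H]2Oc3c(OC)cc(C(=O)[C@H]4C(=O)OC[C@@H]4[C@H](O[Si](CC)(CC)CC)c4cc(OC)c(O[Si](C(C)C)(C(C)C)C(C)C)c(OC)c4)cc3[C@H]2CO[Si](c4ccccc4)(c4ccccc4)C(C)(C)C)ccc1O[Si](C(C)C)(C(C)C)C(C)C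
F7 | step 23 | 7'S epimer of aldol lactone 34 | COc1cc([C@H]2Oc3c(OC)cc([C@@H](O)[C@H]4C(=O)OC[C@@H]4[C@H](O[Si](CC)(CC)CC)c4cc(OC)c(O[Si](C(C)C)(C(C)C)C(C)C)c(OC)c4)cc3[C@H]2CO[Si](c4ccccc4)(c4ccccc4)C(C)(C)C)ccc1O[Si](C(C)C)(C(C)C)C(C)C
F8 | step 23 | 7'S triol | COc1cc([C@H]2Oc3c(OC)cc([C@@H](O)[C@@H](CO)[C@H](CO)[C@H](O[Si](CC)(CC)CC)c4cc(OC)c(O[Si](C(C)C)(C(C)C)C(C)C)c(OC)c4)cc3[C@H]2CO[Si](c4ccccc4)(c4ccccc4)C(C)(C)C)ccc1O[Si](C(C)C)(C(C)C)C(C)C
F9 | step 23 | 9,9'-bis-mesylate of F8 | COc1cc([C@H]2Oc3c(OC)cc([C@@H](O)[C@@H](COS(C)(=O)=O)[C@H](COS(C)(=O)=O)[C@H](O[Si](CC)(CC)CC)c4cc(OC)c(O[Si](C(C)C)(C(C)C)C(C)C)c(OC)c4)cc3[C@H]2CO[Si](c4ccccc4)(c4ccccc4)C(C)(C)C)ccc1O[Si](C(C)C)(C(C)C)C(C)C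
F10 | step 23 | C9' mesylate of 36 (C7–OTES retained) | COc1cc([C@H]2Oc3c(OC)cc([C@H]4OC[C@H]([C@H](O[Si](CC)(CC)CC)c5cc(OC)c(O[Si](C(C)C)(C(C)C)C(C)C)c(OC)c5)[C@@H]4COS(C)(=O)=O)cc3[C@H]2CO[Si](c4ccccc4)(c4ccccc4)C(C)(C)C)ccc1O[Si](C(C)C)(C(C)C)C(C)C
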